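The tetrahydropyran ring (O1, C2 aryl, C4 hydroxyl, C6 4-hydroxyphenethyl) is disconnected at C3–C4. This bond involves neither C2 nor C6. Both carbinol carbons can therefore be set beforehand on O1 in an acyclic bis-secondary ether, and a boron atom on C4 marks the one carbon that will receive oxygen. Ring-closing metathesis of a diene ether carrying a vinyl group on C2 and a 2-(pinacolboryl)allyl group on C6 forms C3=C4 and the six-membered ring in one operation. Boron is installed only after ether formation, because an alkoxide four atoms from a boronate would be trapped as a cyclic borate. Oxidation, axial hydride delivery and hydrogenolysis then give the target.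

Key step: step 10

Assumption: the (Sa,Sc,Sc) antipode of the phosphoramidite in step 7 is taken to give the (S)-configured branched ether, the usual sense of induction of this catalyst family with cinnamyl carbonates. If a test reaction shows the opposite sense, the equally available (Ra,Rc,Rc) antipode is used and nothing else changes.

Step 1
Reactants: 1 3,4-dihydroxy-5-methoxybenzaldehyde (5-hydroxyvanillin)
Product: 2 3,4-bis(benzyloxy)-5-methoxybenzaldehyde
Conditions: BnBr (2.3 equiv), K2CO3, DMF, 60 °C, N2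
Reagents that add atoms: benzyl bromide, BrCc1ccccc1
Why: Williamson ether synthesis, in which both catechol phenoxides are alkylated by the benzylic bromide while the aldehyde is inert to carbonate base, and benzyl is chosen because all three phenol protecting groups can then leave together in step 13.

Step 2
Reactants: 2 3,4-bis(benzyloxy)-5-methoxybenzaldehyde; 3 ethyl (triphenylphosphoranylidene)acetate
Product: 4 ethyl (E)-3-[3,4-bis(benzyloxy)-5-methoxyphenyl]prop-2-enoate
Conditions: toluene, 90 °C
Reagents that add atoms: none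
Why: Wittig olefination with a stabilised ylide, which with aromatic aldehydes should give the (E)-enoate needed for a linear (E)-allyl electrophile and touches no other group.

Step 3
Reactants: 4 ethyl (E)-3-[3,4-bis(benzyloxy)-5-methoxyphenyl]prop-2-enoate
Product: 5 (E)-3-[3,4-bis(benzyloxy)-5-methoxyphenyl]prop-2-en-1-ol
Conditions: iBu2AlH (2.3 equiv), CH2Cl2, −78 to 0 °C
Reagents that add atoms: none
Why: 1,2-reduction of a conjugated ester with a dialkylaluminium hydride, which delivers two hydrides to the carbonyl carbon at low temperature without touching the alkene geometry or the benzyl ethers.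

Step 4
Reactants: 5 (E)-3-[3,4-bis(benzyloxy)-5-methoxyphenyl]prop-2-en-1-ol
Product: 6 tert-butyl (E)-3-[3,4-bis(benzyloxy)-5-methoxyphenyl]prop-2-en-1-yl carbonate
Conditions: Boc2O, Bu4NHSO4 (cat.), 30% aq NaOH, CH2Cl2, 0 °C to rt
Reagents that add atoms: di-tert-butyl dicarbonate, CC(C)(C)OC(=O)OC(=O)OC(C)(C)C
Why: phase-transfer O-acylation of a primary allylic alcohol with the pyrocarbonate; the tert-butyl carbonate is preferred as leaving group because the tert-butoxide it releases in step 7 is too hindered to compete as nucleophile.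

Step 5
Reactants: 7 4-(benzyloxy)benzyl chloride; 8 (S)-epichlorohydrin
Product: 11 (S)-2-[2-(4-benzyloxyphenyl)ethyl]oxirane, via benzylic Grignard reagent 9 (not isolated), via chlorohydrin 10 (not isolated)
Conditions: 7, Mg, THF, 0 °C (slow addition); CuI (10 mol%), 8, −40 to 0 °C; then 6 M aq NaOH added to the same flask, rt
Reagents that add atoms: none
Why: copper-catalysed Grignard opening of the epoxide at its unsubstituted carbon followed by intramolecular Williamson closure (3-exo-tet) of the chlorohydrin; the C–O bond at the stereocentre is never broken, so the configuration of 8 is carried unchanged into 11 and becomes C6.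

Step 6
Reactants: 11 (S)-2-[2-(4-benzyloxyphenyl)ethyl]oxirane; 12 (triisopropylsilyl)acetylene
Product: 14 (S)-1-(4-benzyloxyphenyl)-6-(triisopropylsilyl)hex-5-yn-3-ol, via lithium acetylide 13 (not isolated)
Conditions: 12, nBuLi, THF, −78 °C; BF3·OEt2; then 11, −78 °C
Reagents that add atoms: none
Why: BF3-promoted opening of a terminal epoxide by a lithium acetylide (Yamaguchi–Hirao alkynylation) at the less hindered carbon, again without touching the carbinol centre; the bulky silyl group masks the acidic alkyne C–H that would otherwise consume the copper alkoxide of step 7, and it resists alkoxide-induced desilylation.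

Step 7
Reactants: 14 (S)-1-(4-benzyloxyphenyl)-6-(triisopropylsilyl)hex-5-yn-3-ol; 6 tert-butyl (E)-3-[3,4-bis(benzyloxy)-5-methoxyphenyl]prop-2-en-1-yl carbonate
Product: 17 (3S)-3-[(1S)-1-(3,4-bis(benzyloxy)-5-methoxyphenyl)allyloxy]-1-(4-benzyloxyphenyl)-6-(triisopropylsilyl)hex-5-yne, via lithium alkoxide 15 (not isolated), via copper alkoxide 16 (not isolated)
Conditions: 14 (1.5 equiv), nBuLi, THF, 0 °C; CuI, rt; then 6, [Ir(cod)Cl]2 (2 mol%), (Sa,Sc,Sc)-O,O'-(1,1'-binaphthyl-2,2'-diyl)-N,N-bis(1-phenylethyl)phosphoramidite (4 mol%), THF, rt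
Reagents that add atoms: none
Why: iridium-catalysed asymmetric allylic etherification with a monovalent copper alkoxide, in which the cyclometalated iridium–phosphoramidite complex ionises the linear carbonate and the soft alkoxide attacks the aryl-bearing allyl terminus anti to the metal, so that the branched ether forms and the new benzylic centre (future C2, S) is set by the ligand antipode, while the centre of 14 is retained because only its O–H bond reacts.

Step 8
Reactants: 17 (3S)-3-[(1S)-1-(3,4-bis(benzyloxy)-5-methoxyphenyl)allyloxy]-1-(4-benzyloxyphenyl)-6-(triisopropylsilyl)hex-5-yne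
Product: 18 (3S)-3-[(1S)-1-(3,4-bis(benzyloxy)-5-methoxyphenyl)allyloxy]-1-(4-benzyloxyphenyl)hex-5-yne
Conditions: Bu4NF (1.1 equiv), THF, 0 °C to rt
Reagents that add atoms: none
Why: fluoride-induced protodesilylation of an alkynylsilane, to which the ethers, the vinyl group and both stereocentres are inert.

Step 9
Reactants: 18 (3S)-3-[(1S)-1-(3,4-bis(benzyloxy)-5-methoxyphenyl)allyloxy]-1-(4-benzyloxyphenyl)hex-5-yne; 19 bis(pinacolato)diboron
Product: 20 2-{(4S)-4-[(1S)-1-(3,4-bis(benzyloxy)-5-methoxyphenyl)allyloxy]-6-(4-benzyloxyphenyl)hex-1-en-2-yl}-4,4,5,5-tetramethyl-1,3,2-dioxaborolane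
Conditions: 19 (1.05 equiv), (Et2CAAC)CuCl (5 mol%; Et2CAAC = 1-(2,6-diisopropylphenyl)-3,3-diethyl-5,5-dimethylpyrrolidin-2-ylidene), NaOtBu (10 mol%), MeOH (2 equiv), THF, 0 °C to rt
Reagents that add atoms: none
Why: copper-catalysed Markovnikov protoboration of a terminal alkyne, in which the carbene-ligated Cu–Bpin species adds syn across the triple bond with boron on the internal carbon, methanol protonates the alkenylcopper, and the alkyne reacts far faster than the unactivated vinyl group, so that boron arrives only after all alkoxide chemistry is over.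

Step 10
Reactants: 20 2-{(4S)-4-[(1S)-1-(3,4-bis(benzyloxy)-5-methoxyphenyl)allyloxy]-6-(4-benzyloxyphenyl)hex-1-en-2-yl}-4,4,5,5-tetramethyl-1,3,2-dioxaborolane
Product: 21 (2S,6S)-2-[3,4-bis(benzyloxy)-5-methoxyphenyl]-6-[2-(4-benzyloxyphenyl)ethyl]-4-(4,4,5,5-tetramethyl-1,3,2-dioxaborolan-2-yl)-5,6-dihydro-2H-pyran
Conditions: second-generation Hoveyda–Grubbs catalyst RuCl2(SIMes)(=CH-C6H4-2-OiPr) (5–10 mol%), 1,4-benzoquinone (20 mol%), toluene (0.005 M), 70 °C, argon sparge
Reagents that add atoms: none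
Why: Ring-closing alkene metathesis, in which the ruthenium carbene first exchanges with the unhindered monosubstituted vinyl group on C2, the resulting alkylidene at C3 adds intramolecularly to the 1,1-disubstituted boryl alkene by [2+2] cycloaddition, and cycloreversion gives the C3=C4 bond and a ruthenium methylidene that carries the chain, with ethylene as the only co-product. The closest known reaction type is the closure of dienes containing a 2-boryl-1-alkene unit to five- to seven-membered cyclic alkenyl boronates with ruthenium carbenes. The ring O1–C2–C3–C4–C5–C6 closes as a six-membered ring with an endocyclic double bond, the two alkene termini being held close by the branched bis-secondary ether. No stereocentre is formed and none is touched, because C2 and C6 are sp3 spectators fixed in steps 7 and 5. The step needs ring closure to win over intermolecular metathesis and the hindered alkene to react once only, which is secured by high dilution, removal of ethylene and the reluctance of a 2-boryl-1-alkene to homodimerise, while the boron on C4 fixes the later site of oxygenation. 1,4-Benzoquinone is added to intercept ruthenium hydrides that could move the double bond towards the doubly activated C2–H.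

Step 11
Reactants: 21 (2S,6S)-2-[3,4-bis(benzyloxy)-5-methoxyphenyl]-6-[2-(4-benzyloxyphenyl)ethyl]-4-(4,4,5,5-tetramethyl-1,3,2-dioxaborolan-2-yl)-5,6-dihydro-2H-pyran
Product: 23 (2S,6S)-2-[3,4-bis(benzyloxy)-5-methoxyphenyl]-6-[2-(4-benzyloxyphenyl)ethyl]tetrahydropyran-4-one, via enol 22 (not isolated)
Conditions: NaBO3·4H2O (4 equiv), THF/H2O 1:1, rt
Reagents that add atoms: sodium perborate (NaBO3·4H2O), O[B-]1(O)OO[B-](O)(O)OO1.[Na+].[Na+]
Why: perborate oxidation of a carbon–boron bond (peroxide addition to boron and 1,2-shift of the alkenyl carbon to oxygen) gives the C4 enol, which tautomerises to the ketone; the mild medium spares the ethers, and any reversible oxa-Michael opening can only return the more stable cis-2,6 isomer.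

Step 12
Reactants: 23 (2S,6S)-2-[3,4-bis(benzyloxy)-5-methoxyphenyl]-6-[2-(4-benzyloxyphenyl)ethyl]tetrahydropyran-4-one
Product: 24 (2S,4R,6S)-2-[3,4-bis(benzyloxy)-5-methoxyphenyl]-6-[2-(4-benzyloxyphenyl)ethyl]tetrahydropyran-4-ol
Conditions: NaBH4, MeOH/CH2Cl2, −40 to 0 °C
Reagents that add atoms: none
Why: borohydride reduction of a conformationally locked six-membered ketone, in which both C2 and C6 substituents sit equatorial, the small hydride attacks along the axial trajectory and the equatorial (4R) alcohol, cis to both substituents, should result.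

Step 13
Reactants: 24 (2S,4R,6S)-2-[3,4-bis(benzyloxy)-5-methoxyphenyl]-6-[2-(4-benzyloxyphenyl)ethyl]tetrahydropyran-4-ol
Product: 25 (2S,4R,6S)-2-(3,4-dihydroxy-5-methoxyphenyl)-6-[2-(4-hydroxyphenyl)ethyl]tetrahydropyran-4-ol (CNP0186008.1)
Conditions: H2 (1 atm), 10% Pd/C, EtOAc/EtOH, rt
Reagents that add atoms: none
Why: catalytic hydrogenolysis of the three aryl benzyl ethers, which are cleaved much faster than the secondary benzylic C2–O1 ring bond in a neutral solvent, so the reaction is stopped after uptake of three equivalents of hydrogen and the catechol is handled under inert gas.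

Compound list
1 | 3,4-dihydroxy-5-methoxybenzaldehyde | COc1cc(C=O)cc(O)c1O | starting material
2 | 3,4-bis(benzyloxy)-5-methoxybenzaldehyde | COc1cc(C=O)cc(OCc2ccccc2)c1OCc1ccccc1 | intermediate
3 | ethyl (triphenylphosphoranylidene)acetate | CCOC(=O)C=P(c1ccccc1)(c1ccccc1)c1ccccc1 | starting material
4 | ethyl (E)-3-[3,4-bis(benzyloxy)-5-methoxyphenyl]prop-2-enoate | COc1cc(/C=C/C(=O)OCC)cc(OCc2ccccc2)c1OCc1ccccc1 | intermediate
5 | (E)-3-[3,4-bis(benzyloxy)-5-methoxyphenyl]prop-2-en-1-ol | COc1cc(/C=C/CO)cc(OCc2ccccc2)c1OCc1ccccc1 | intermediate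
6 | tert-butyl (E)-3-[3,4-bis(benzyloxy)-5-methoxyphenyl]prop-2-en-1-yl carbonate | COc1cc(/C=C/COC(=O)OC(C)(C)C)cc(OCc2ccccc2)c1OCc1ccccc1 | intermediate
7 | 4-(benzyloxy)benzyl chloride | ClCc1ccc(OCc2ccccc2)cc1 | starting material
8 | (S)-epichlorohydrin | ClC[C@@H]1CO1 | starting material
9 | 4-(benzyloxy)benzylmagnesium chloride | Cl[Mg]Cc1ccc(OCc2ccccc2)cc1 | intermediate
10 | (S)-4-(4-benzyloxyphenyl)-1-chlorobutan-2-ol | ClC[C@@H](O)CCc1ccc(OCc2ccccc2)cc1 | intermediate
11 | (S)-2-[2-(4-benzyloxyphenyl)ethyl]oxirane | C1[C@@H](O1)CCc2ccc(OCc3ccccc3)cc2 | intermediate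
12 | (triisopropylsilyl)acetylene | C#C[Si](C(C)C)(C(C)C)C(C)C | starting material
13 | lithium (triisopropylsilyl)acetylide | [Li]C#C[Si](C(C)C)(C(C)C)C(C)C | intermediate
14 | (S)-1-(4-benzyloxyphenyl)-6-(triisopropylsilyl)hex-5-yn-3-ol | CC(C)[Si](C#CC[C@@H](O)CCc1ccc(OCc2ccccc2)cc1)(C(C)C)C(C)C | intermediate
15 | lithium alkoxide of 14 | CC(C)[Si](C#CC[C@@H](O[Li])CCc1ccc(OCc2ccccc2)cc1)(C(C)C)C(C)C | intermediate
16 | monovalent copper alkoxide of 14 | CC(C)[Si](C#CC[C@@H](O[Cu])CCc1ccc(OCc2ccccc2)cc1)(C(C)C)C(C)C | intermediate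
17 | (3S)-3-[(1S)-1-(3,4-bis(benzyloxy)-5-methoxyphenyl)allyloxy]-1-(4-benzyloxyphenyl)-6-(triisopropylsilyl)hex-5-yne | COc1cc([C@H](C=C)O[C@@H](CCc3ccc(OCc4ccccc4)cc3)CC#C[Si](C(C)C)(C(C)C)C(C)C)cc(OCc2ccccc2)c1OCc1ccccc1 | intermediate
18 | (3S)-3-[(1S)-1-(3,4-bis(benzyloxy)-5-methoxyphenyl)allyloxy]-1-(4-benzyloxyphenyl)hex-5-yne | COc1cc([C@H](C=C)O[C@@H](CCc3ccc(OCc4ccccc4)cc3)CC#C)cc(OCc2ccccc2)c1OCc1ccccc1 | intermediate
19 | bis(pinacolato)diboron | CC1(C)OB(OC1(C)C)B1OC(C)(C)C(C)(C)O1 | starting material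
20 | 2-{(4S)-4-[(1S)-1-(3,4-bis(benzyloxy)-5-methoxyphenyl)allyloxy]-6-(4-benzyloxyphenyl)hex-1-en-2-yl}-4,4,5,5-tetramethyl-1,3,2-dioxaborolane | COc1cc([C@H](C=C)O[C@@H](CCc3ccc(OCc4ccccc4)cc3)CC(=C)B5OC(C)(C)C(C)(C)O5)cc(OCc2ccccc2)c1OCc1ccccc1 | intermediate
21 | (2S,6S)-2-[3,4-bis(benzyloxy)-5-methoxyphenyl]-6-[2-(4-benzyloxyphenyl)ethyl]-4-(4,4,5,5-tetramethyl-1,3,2-dioxaborolan-2-yl)-5,6-dihydro-2H-pyran | COc1cc([C@@H]3C=C(B5OC(C)(C)C(C)(C)O5)C[C@H](CCc4ccc(OCc6ccccc6)cc4)O3)cc(OCc2ccccc2)c1OCc1ccccc1 | intermediate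
22 | (2S,6S)-2-[3,4-bis(benzyloxy)-5-methoxyphenyl]-6-[2-(4-benzyloxyphenyl)ethyl]-5,6-dihydro-2H-pyran-4-ol (enol) | COc1cc([C@@H]3C=C(O)C[C@H](CCc4ccc(OCc6ccccc6)cc4)O3)cc(OCc2ccccc2)c1OCc1ccccc1 | intermediate
23 | (2S,6S)-2-[3,4-bis(benzyloxy)-5-methoxyphenyl]-6-[2-(4-benzyloxyphenyl)ethyl]tetrahydropyran-4-one | COc1cc([C@@H]3CC(=O)C[C@H](CCc4ccc(OCc6ccccc6)cc4)O3)cc(OCc2ccccc2)c1OCc1ccccc1 | intermediate
24 | (2S,4R,6S)-2-[3,4-bis(benzyloxy)-5-methoxyphenyl]-6-[2-(4-benzyloxyphenyl)ethyl]tetrahydropyran-4-ol | COc1cc([C@@H]3C[C@H](O)C[C@H](CCc4ccc(OCc6ccccc6)cc4)O3)cc(OCc2ccccc2)c1OCc1ccccc1 | intermediate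
25 | (2S,4R,6S)-2-(3,4-dihydroxy-5-methoxyphenyl)-6-[2-(4-hydroxyphenyl)ethyl]tetrahydropyran-4-ol, all three ring substituents cis | COc1cc([C@@H]2C[C@H](O)C[C@H](CCc3ccc(O)cc3)O2)cc(O)c1O | target

Total step count: 13.
Longest linear sequence: 11 steps (1 → 2 → 4 → 5 → 6 → 17 → 18 → 20 → 21 → 23 → 24 → 25). The branch from 7 and 8 joins in step 7 after two steps.

Steps most likely to fail

1. Step 10.
- **What may go wrong:** The hindered boryl alkene may be too slow to enter the metallacycle. The alkylidene on C3 would then couple vinyl ends intermolecularly or decay, or ruthenium hydrides formed on decay would shift the vinyl double bond into conjugation with the aryl ring.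
- **Fallback:** The ring is built by a Prins cyclisation instead of metathesis. It sets out from epoxide 11, which is opened with vinylmagnesium bromide and catalytic CuI in THF to (S)-1-(4-benzyloxyphenyl)hex-5-en-3-ol F1. Condensation of F1 with aldehyde 2 in CH2Cl2/trifluoroacetic acid at 0 °C forms the oxocarbenium ion. This closes through a chair with all substituents equatorial to (2S,4R,6S)-2-[3,4-bis(benzyloxy)-5-methoxyphenyl]-6-[2-(4-benzyloxyphenyl)ethyl]tetrahydropyran-4-yl trifluoroacetate F2. Methanolysis (K2CO3, MeOH) comes back to the route at 24.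

2. Step 9.
- **What may go wrong:** Regiocontrol may be lost, with boron delivered to the terminal carbon, because only a remote ether oxygen polarises the alkyne. A second borylcupration of the product is also possible, as is borylcupration of the vinyl group followed by expulsion of the alkoxide.
- **Fallback:** Silicon replaces boron as the C4 marker. It sets out from enyne 18. Markovnikov hydrosilylation with benzyldimethylsilane and [Cp*Ru(MeCN)3]PF6 in acetone at 0 °C is selective for alkynes over alkenes and should give benzyl{(4S)-4-[(1S)-1-(3,4-bis(benzyloxy)-5-methoxyphenyl)allyloxy]-6-(4-benzyloxyphenyl)hex-1-en-2-yl}dimethylsilane F3. Ring-closing metathesis under the conditions of step 10 gives benzyl{(2S,6S)-2-[3,4-bis(benzyloxy)-5-methoxyphenyl]-6-[2-(4-benzyloxyphenyl)ethyl]-5,6-dihydro-2H-pyran-4-yl}dimethylsilane F4. Tamao–Fleming oxidation (Bu4NF, then H2O2, KHCO3, MeOH/THF) comes back to the route at ketone 23.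

3. Step 7.
- **What may go wrong:** Attack of the hindered secondary copper alkoxide may be sluggish. It may occur at the unsubstituted allyl terminus to give the linear ether. Facial selectivity may be poor if ligand and resident stereocentre are mismatched.
- **Fallback:** The C2–O1 bond is made intramolecularly under thermodynamic control. It sets out from 14 and aldehyde 2. Desilylation of 14 (Bu4NF, THF) gives (S)-1-(4-benzyloxyphenyl)hex-5-yn-3-ol F5. Markovnikov hydration ((IPr)AuCl/AgSbF6, dioxane/water) gives (S)-6-(4-benzyloxyphenyl)-4-hydroxyhexan-2-one F6. Claisen–Schmidt condensation at the methyl group with 2 (Ba(OH)2, MeOH) gives (S,E)-1-[3,4-bis(benzyloxy)-5-methoxyphenyl]-7-(4-benzyloxyphenyl)-5-hydroxyhept-1-en-3-one F7. This closes by 6-endo-trig oxa-Michael addition under equilibrating conditions (catalytic DBU) to the more stable cis isomer and comes back to the route at ketone 23.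

Further compounds
F1 | step 10 | (S)-1-(4-benzyloxyphenyl)hex-5-en-3-ol | C=CC[C@@H](O)CCc1ccc(OCc2ccccc2)cc1
F2 | step 10 | (2S,4R,6S)-2-[3,4-bis(benzyloxy)-5-methoxyphenyl]-6-[2-(4-benzyloxyphenyl)ethyl]tetrahydropyran-4-yl trifluoroacetate | COc1cc([C@@H]3C[C@H](OC(=O)C(F)(F)F)C[C@H](CCc4ccc(OCc6ccccc6)cc4)O3)cc(OCc2ccccc2)c1OCc1ccccc1
F3 | step 9 | benzyl{(4S)-4-[(1S)-1-(3,4-bis(benzyloxy)-5-methoxyphenyl)allyloxy]-6-(4-benzyloxyphenyl)hex-1-en-2-yl}dimethylsilane | COc1cc([C@H](C=C)O[C@@H](CCc3ccc(OCc4ccccc4)cc3)CC(=C)[Si](C)(C)Cc5ccccc5)cc(OCc2ccccc2)c1OCc1ccccc1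
F4 | step 9 | benzyl{(2S,6S)-2-[3,4-bis(benzyloxy)-5-methoxyphenyl]-6-[2-(4-benzyloxyphenyl)ethyl]-5,6-dihydro-2H-pyran-4-yl}dimethylsilane | COc1cc([C@@H]3C=C([Si](C)(C)Cc5ccccc5)C[C@H](CCc4ccc(OCc6ccccc6)cc4)O3)cc(OCc2ccccc2)c1OCc1ccccc1
F5 | step 7 | (S)-1-(4-benzyloxyphenyl)hex-5-yn-3-ol | C#CC[C@@H](O)CCc1ccc(OCc2ccccc2)cc1
F6 | step 7 | (S)-6-(4-benzyloxyphenyl)-4-hydroxyhexan-2-one | CC(=O)C[C@@H](O)CCc1ccc(OCc2ccccc2)cc1
F7 | step 7 | (S,E)-1-[3,4-bis(benzyloxy)-5-methoxyphenyl]-7-(4-benzyloxyphenyl)-5-hydroxyhept-1-en-3-one | COc1cc(/C=C/C(=O)C[C@@H](O)CCc2ccc(OCc3ccccc3)cc2)cc(OCc2ccccc2)c1OCc1ccccc1
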